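The numbers in the tables were generated by integration with constants of no real substance; the scatter is artificial.

Slowness is the first thing these runs show, and the level is the question at 15 d. West, with 33 mM of free catalyst, reads 58% of target at 2.50 d, while north, with 22 mM, reads 57% at the later time of 4.00 d.

| flask | starting material | reagent | free catalyst | remark | time |
|---|---|---|---|---|---|
| west | 0.30 M (in portions, 3) | 0.21 M | 33 mM | the very flask that is asked about, followed so far; portions every 12 h |  |
| north | 0.30 M (in portions, 3) | 0.21 M | 22 mM | run made earlier; portions every 12 h |  |
| flask | 0.30 M (in portions, 3) | 0.210 M | 33 mM | the portions of starting material follow each other after 12 h, the first at the start | 15 d |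

| run | time / d | target / % | catalyst intermediate C / % |
|---|---|---|---|
| west | 1.04 | 35 | 0 |
| west | 2.50 | 58 | 3 |
| west | 3.00 | 57 | 3 |
| west | 5.00 | 58 | 2 |
| north | 4.00 | 57 | 0 |
| north | 8.00 | 62 | 5 |
| north | 12.0 | 59 | 3 |
| north | 15.0 | 60 | 3 |

(standard deviation of a reading: 1.5 percentage points)

- the reaction counts as stopped when no species that holds the starting material changes by six tenths of a point or more over the second half of the time

* why nothing more happens at 15 d, or that something still does (the reagent has run out first / no working catalyst is left / all of the starting material has reacted / it is still moving / forward and back rates have come level)
* amount of target at 15 d, in percent of the starting material charged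
* amount of catalyst intermediate C at 15 d, in percent of the starting material charged

I build the flask up one process at a time. With the main step alone, one reagent per starting material, the reagent is the limiting reagent, 0.210 M against 0.30 M, and target plus C can reach 70.0% of the starting material. Over its flat readings west averages 57.7% of target and 2.67% of C, and north averages 60.3% and 3.67%, so both stop short of that.

Next I add the way back, and for it I carry one number. Target plus C over the starting material outside them, times the reagent in them over the reagent outside them, reads 9.49 in west and 19.0 in north. Both rest on readings with a scatter of 1.5 percentage points, and the reagent outside target and C is a small difference, so I take their geometric mean, 13.4, as the plateau quotient, that same ratio read as a reaction quotient where the target stops rising. Solved for the charges of this flask, it lowers target plus C to 62.3%.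

Last comes the catalyst's hold. In the west readings C keeps about 2.67%, which I take from the target. So I commit to 59.7% of target and 2.67% of C at 15 d, with forward and back rates level.

The forecast says: forward and back rates have come level, with 58.5% of target and 3% of C. Its ground is: “A plateau that is independent of catalyst and short of the stoichiometric limit points to equilibrium.” Its target and mine lie 1.2 points apart.

The flask gives 57.9% of target and 2.68% of C at 15 d, and its ending is: forward and back rates have come level; at 150 d the target still stands at 57.9%.

    catalyst intermediate C ⇌ free catalyst + target (K = 0.340 M, k = 2.60 h⁻¹)
    reagent + free catalyst ⇌ catalyst intermediate A (K = 7.20 M⁻¹, k = 670 M⁻¹ h⁻¹)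
    catalyst intermediate A ⇌ by-product + catalyst intermediate B (K = 0.610 M, k = 1.20 h⁻¹)
    starting material + catalyst intermediate B ⇌ catalyst intermediate C (K = 9.70 M⁻¹, k = 2.60 M⁻¹ h⁻¹)

Target plus C in this flask comes to 60.6%, against the 62.3% reckoned from the plateau quotient of 13.4. Put on the neighbouring flask with 0.75 M of starting material, the same quotient gives target plus C of 27.2% of its charge, and that flask holds 27.0%, with 73.0% left as starting material.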